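**Retrosynthetic overview**
1. Target 18 comes from its tert-butyl ester 17 by acidolysis, 17 from hydroxy acetate 16 by tigloylation of O4, and 16 from epoxy enoate 15: acetate opens the C4–C5 epoxide at C5 with inversion, so one epoxide delivers the trans O4/O5 pair already differentiated.
2. 15 comes from cycloadduct 12 by one peracid operation (C4=C5 epoxidation plus Baeyer–Villiger excision of a temporary C2 formyl group) and E1cB loss of formate, which creates C1=C2.
3. Key disconnection: the carbocycle C1–C6 is opened across C2–C3 and C1–C6 into dienyl ester 5 (C3–C6, already carrying the O3 6-methylheptanoate) and the C1=C2 unit with its carboxyl carbon, used as tert-butyl (E)-4-oxobut-2-enoate 9.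
4. Enabling feature: in the cyclohexene ring the C1=C2 alkene is flanked by the C2–C3 and C1–C6 single bonds and C3 bears oxygen, which is the retron of a [4+2] cycloaddition of a 1-acyloxybutadiene. The C2–CHO bond, absent from the target, is the iminium handle that turns the orientation to carboxyl at C1 / oxygen at C3 and carries the asymmetric induction.
5. Ring order: the cyclohexene is the only ring of the target and is formed in step 4; the 4,5-epoxide is a temporary ring (formed in step 5, opened in step 7).

Key step: step 4

Remark: ring positions are numbered as in the target throughout (C1 carries the carboxyl carbon; C3, C4 and C5 carry the ester oxygens); the CIP letter at C3 changes from S in 12 to R from 13 on only because substituent priorities change, not the geometry; 1, 2, 6 and 7 (the last as its aqueous solution) are taken as commercial.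

**Route**

Step 1
Reactants: 1 6-methylheptanoic acid; 2 (E)-but-2-enal (crotonaldehyde)
Product: 5 (1E)-buta-1,3-dien-1-yl 6-methylheptanoate, via 6-methylheptanoyl chloride 3 (not isolated), via potassium buta-1,3-dien-1-olate 4 (not isolated)
Conditions: 1, (COCl)2, DMF (cat.), CH2Cl2, 0 °C to rt, concentrate; 2, KOtBu, THF, −78 °C; then 3, −78 °C to rt
Reagents that add atoms: none
Why: Vilsmeier-type conversion of the acid into its chloride and O-acylation of the potassium dienolate formed by γ-deprotonation of crotonaldehyde should give the enol ester mainly as the (E)-isomer, the only one that can react in the s-cis form later.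

Step 2
Reactants: 6 tert-butyl (triphenylphosphoranylidene)acetate; 7 2,2-dimethoxyacetaldehyde
Product: 8 tert-butyl (2E)-4,4-dimethoxybut-2-enoate
Conditions: CH2Cl2, rt
Reagents that add atoms: none
Why: Wittig olefination of the aldehyde with the ester-stabilised ylide should give the (E)-enoate while the acetal keeps the second aldehyde masked.

Step 3
Reactants: 8 tert-butyl (2E)-4,4-dimethoxybut-2-enoate
Product: 9 tert-butyl (2E)-4-oxobut-2-enoate
Conditions: Amberlyst 15 (sulfonic acid resin), acetone/H2O, rt
Reagents that add atoms: water, O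
Why: Acid-catalysed acetal hydrolysis on a sulfonic acid resin should unmask the aldehyde without cleaving the tert-butyl ester or isomerising the (E)-alkene.

Step 4
Reactants: 5 (1E)-buta-1,3-dien-1-yl 6-methylheptanoate; 9 tert-butyl (2E)-4-oxobut-2-enoate
Product: 12 tert-butyl (1S,2R,3S)-2-formyl-3-[(6-methylheptanoyl)oxy]cyclohex-4-ene-1-carboxylate (formyl cis to the C3 ester, tert-butyl ester trans to formyl), via dienophile iminium chloride 10 (not isolated), via cycloadduct iminium chloride 11 (not isolated)
Conditions: (5S)-5-benzyl-2,2,3-trimethylimidazolidin-4-one hydrochloride (20 mol %), 5 (3 equiv), MeCN/H2O 95:5, 0 °C to rt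
Reagents that add atoms: none
Why: Condensation of enal 9 with the (5S)-imidazolidinone gives the (E)-iminium ion 10, whose lowered LUMO engages diene 5 in a concerted, asynchronous [4+2] cycloaddition, and hydrolysis of the cycloadduct iminium 11 releases 12 and the catalyst. The closest known reaction type is the imidazolidinone-catalysed Diels–Alder reaction of enals with acyclic dienes, 1-acetoxybutadiene included. The six-membered carbocycle is closed by a suprafacial [4π+2π] cycloaddition in which the C6–C1 and C3–C2 bonds form in the same transition state. C1 and C2 are set by the catalyst, whose benzyl group covers one face of the iminium π-system so that the diene adds to the open face of the (E)-enal (1S,2R), and C3 is set relative to C2 by the endo orientation of the iminium unit towards the (E)-dienyl ester, which places the formyl group and the C3 ester cis (3S in 12, the geometry that becomes 3R of the target). The regiochemistry needed (C3 to the formyl-bearing carbon, C6 to the carboxyl-bearing carbon) follows from pairing the largest HOMO coefficient of the 1-acyloxydiene at C6 with the largest LUMO coefficient at the iminium β-carbon, so the temporary formyl group overrides the ester and gives the carboxyl/O3 relationship that a propiolate would not give. The step also needs endo over exo selectivity, which the cationic iminium should favour over the tert-butyl ester; any exo adduct is a diastereomer and is removed by chromatography.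

Step 5
Reactants: 12 tert-butyl (1S,2R,3S)-2-formyl-3-[(6-methylheptanoyl)oxy]cyclohex-4-ene-1-carboxylate
Product: 14 tert-butyl (1S,2R,3R,4R,5R)-4,5-epoxy-2-(formyloxy)-3-[(6-methylheptanoyl)oxy]cyclohexane-1-carboxylate (epoxide trans to the C3 ester), via epoxy aldehyde 13 (not isolated)
Conditions: mCPBA (2.5 equiv), Na2HPO4, CH2Cl2, 0 °C to rt
Reagents that add atoms: 3-chloroperbenzoic acid (mCPBA), OOC(=O)c1cccc(Cl)c1
Why: Prilezhaev epoxidation of the C4=C5 alkene from the face opposite the pseudoaxial C3 ester and the cis C2 formyl group sets C4 and C5 (epoxide trans to O3), and the same peracid then effects a Baeyer–Villiger oxidation of the α-branched aldehyde in which the secondary C2 migrates with retention to give the formate.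

Step 6
Reactants: 14 tert-butyl (1S,2R,3R,4R,5R)-4,5-epoxy-2-(formyloxy)-3-[(6-methylheptanoyl)oxy]cyclohexane-1-carboxylate
Product: 15 tert-butyl (3R,4R,5R)-4,5-epoxy-3-[(6-methylheptanoyl)oxy]cyclohex-1-ene-1-carboxylate
Conditions: DBU (1.1 equiv), CH2Cl2, 0 °C
Reagents that add atoms: none
Why: E1cB elimination of formate from the β-formyloxy ester should give the conjugated C1=C2 enoate and removes the two temporary stereocenters without touching C3 to C5.

Step 7
Reactants: 15 tert-butyl (3R,4R,5R)-4,5-epoxy-3-[(6-methylheptanoyl)oxy]cyclohex-1-ene-1-carboxylate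
Product: 16 tert-butyl (3R,4R,5S)-5-acetoxy-4-hydroxy-3-[(6-methylheptanoyl)oxy]cyclohex-1-ene-1-carboxylate
Conditions: CsOAc (1.5 equiv), AcOH (5 equiv), DMF, 55 °C
Reagents that add atoms: acetic acid, CC(=O)O; cesium acetate, CC(=O)[O-].[Cs+]
Why: SN2 ring opening of the epoxide by acetate should occur at C5, the carbon remote from the inductively deactivating C3 ester that also shields the C4 trajectory, with inversion at C5 to give the trans hydroxy acetate, while the acetic acid buffer protonates the C4 alkoxide before an ester can migrate.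

Step 8
Reactants: 16 tert-butyl (3R,4R,5S)-5-acetoxy-4-hydroxy-3-[(6-methylheptanoyl)oxy]cyclohex-1-ene-1-carboxylate
Product: 17 tert-butyl (3R,4R,5S)-5-acetoxy-3-[(6-methylheptanoyl)oxy]-4-{[(2E)-2-methylbut-2-enoyl]oxy}cyclohex-1-ene-1-carboxylate
Conditions: tigloyl chloride (3 equiv), pyridine, DMAP (cat.), CH2Cl2, 0 °C to rt
Reagents that add atoms: tigloyl chloride, C/C=C(\C)C(Cl)=O
Why: DMAP-catalysed O-acylation (nucleophilic catalysis) of the one free secondary hydroxyl at C4 with the acid chloride installs the tigloyl ester without change at any stereocenter.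

Step 9
Reactants: 17 tert-butyl (3R,4R,5S)-5-acetoxy-3-[(6-methylheptanoyl)oxy]-4-{[(2E)-2-methylbut-2-enoyl]oxy}cyclohex-1-ene-1-carboxylate
Product: 18 (3R,4R,5S)-5-acetoxy-3-[(6-methylheptanoyl)oxy]-4-{[(2E)-2-methylbut-2-enoyl]oxy}cyclohex-1-ene-1-carboxylic acid
Conditions: TFA/CH2Cl2 1:4, 0 °C to rt
Reagents that add atoms: none
Why: Acidolysis of the tert-butyl ester (alkyl–oxygen cleavage with loss of isobutene) should free the carboxylic acid while the three other esters and the electron-poor allylic system stay intact.

**Compound list**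
1 | 6-methylheptanoic acid | CC(C)CCCCC(=O)O | starting material
2 | (E)-but-2-enal (crotonaldehyde) | C/C=C/C=O | starting material
3 | 6-methylheptanoyl chloride | CC(C)CCCCC(Cl)=O | intermediate (not isolated)
4 | potassium (1E)-buta-1,3-dien-1-olate | [K+].[O-]/C=C/C=C | intermediate (not isolated)
5 | (1E)-buta-1,3-dien-1-yl 6-methylheptanoate | CC(C)CCCCC(=O)O/C=C/C=C | intermediate
6 | tert-butyl (triphenylphosphoranylidene)acetate | CC(C)(C)OC(=O)C=P(c1ccccc1)(c1ccccc1)c1ccccc1 | starting material
7 | 2,2-dimethoxyacetaldehyde | COC(OC)C=O | starting material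
8 | tert-butyl (2E)-4,4-dimethoxybut-2-enoate | COC(OC)/C=C/C(=O)OC(C)(C)C | intermediate
9 | tert-butyl (2E)-4-oxobut-2-enoate | O=C/C=C/C(=O)OC(C)(C)C | intermediate
10 | (5S)-5-benzyl-1-[(2E)-4-tert-butoxy-4-oxobut-2-en-1-ylidene]-2,2,3-trimethyl-4-oxoimidazolidin-1-ium chloride (iminium ion of 9) | CN1C(=O)[C@H](Cc2ccccc2)[N+](=C/C=C/C(=O)OC(C)(C)C)C1(C)C.[Cl-] | intermediate (not isolated)
11 | iminium chloride of cycloadduct 12 with the (5S)-imidazolidinone (ring stereocenters as in 12) | CC(C)CCCCC(=O)O[C@H]1C=CC[C@H](C(=O)OC(C)(C)C)[C@H]1C=[N+]2[C@@H](Cc3ccccc3)C(=O)N(C)C2(C)C.[Cl-] | intermediate (not isolated)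
12 | tert-butyl (1S,2R,3S)-2-formyl-3-[(6-methylheptanoyl)oxy]cyclohex-4-ene-1-carboxylate | CC(C)CCCCC(=O)O[C@H]1C=CC[C@H](C(=O)OC(C)(C)C)[C@H]1C=O | intermediate
13 | tert-butyl (1S,2R,3R,4R,5R)-4,5-epoxy-2-formyl-3-[(6-methylheptanoyl)oxy]cyclohexane-1-carboxylate | CC(C)CCCCC(=O)O[C@@H]1[C@H](C=O)[C@@H](C(=O)OC(C)(C)C)C[C@H]2O[C@@H]12 | intermediate (not isolated)
14 | tert-butyl (1S,2R,3R,4R,5R)-4,5-epoxy-2-(formyloxy)-3-[(6-methylheptanoyl)oxy]cyclohexane-1-carboxylate | CC(C)CCCCC(=O)O[C@@H]1[C@H](OC=O)[C@@H](C(=O)OC(C)(C)C)C[C@H]2O[C@@H]12 | intermediate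
15 | tert-butyl (3R,4R,5R)-4,5-epoxy-3-[(6-methylheptanoyl)oxy]cyclohex-1-ene-1-carboxylate | CC(C)CCCCC(=O)O[C@@H]1C=C(C(=O)OC(C)(C)C)C[C@H]2O[C@@H]12 | intermediate
16 | tert-butyl (3R,4R,5S)-5-acetoxy-4-hydroxy-3-[(6-methylheptanoyl)oxy]cyclohex-1-ene-1-carboxylate | CC(C)CCCCC(=O)O[C@@H]1C=C(C(=O)OC(C)(C)C)C[C@H](OC(C)=O)[C@H]1O | intermediate
17 | tert-butyl (3R,4R,5S)-5-acetoxy-3-[(6-methylheptanoyl)oxy]-4-{[(2E)-2-methylbut-2-enoyl]oxy}cyclohex-1-ene-1-carboxylate | CC(C)CCCCC(=O)O[C@@H]1C=C(C(=O)OC(C)(C)C)C[C@H](OC(C)=O)[C@H]1OC(=O)/C(C)=C/C | intermediate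
18 | (3R,4R,5S)-5-acetoxy-3-[(6-methylheptanoyl)oxy]-4-{[(2E)-2-methylbut-2-enoyl]oxy}cyclohex-1-ene-1-carboxylic acid | C/C=C(\C)C(=O)O[C@@H]1[C@@H](OC(C)=O)CC(C(=O)O)=C[C@H]1OC(=O)CCCCC(C)C | target

**Step count**
Total step count: 9. Longest linear sequence: 8 steps (steps 2 to 9).

**Steps most likely to fail**

Step 4. The enol ester diene may hydrolyse in the aqueous acidic medium faster than it cycloadds, or the iminium unit may show too little endo preference over the tert-butyl ester, so that most material ends in the exo diastereomer. The fallback sets out from 5 and returns at 15. The formyl handle is replaced by a nitro group, which directs the same orientation and leaves as nitrous acid, and the single enantiomer is secured by resolution instead of catalysis. tert-Butyl acrylate is converted by nitryl iodide addition (I2, AgNO2, Et2O) into tert-butyl 2-iodo-3-nitropropanoate F1 and by elimination of HI (NaOAc) into tert-butyl (E)-3-nitroacrylate F2. Thermal Diels–Alder reaction of F2 with 5 (toluene, rt; nitro group next to the C3 ester carbon and endo) should give the racemic nitro cycloadduct F3. Epoxidation with mCPBA should give the racemic nitro epoxide F4. DBU then eliminates nitrous acid to give the epoxy enoate as the racemate of 15 and its enantiomer F5; preparative chromatography on a chiral stationary phase removes F5 and the route continues from 15.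

Step 5. In the Criegee intermediate hydride may migrate instead of C2, whose migration is slowed by the two β-ester groups, so that the aldehyde is over-oxidised to the C2 carboxylic acid. The fallback sets out from 12 and returns at 15, and removes the formyl carbon by decarboxylation instead of oxygen insertion. Pinnick oxidation (NaClO2, NaH2PO4, 2-methylbut-2-ene, t-BuOH/H2O) should give the C2 carboxylic acid F6. Kochi chlorodecarboxylation (Pb(OAc)4, LiCl, benzene, 80 °C) should give the C2 chloride F7, of which both C2 epimers are usable. Epoxidation with mCPBA anti to the C3 ester should give the epoxy chloride F8, and DBU-induced E1cB loss of HCl leads to 15.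

Step 7. Under the carboxylate conditions an ester may migrate from O3 or O5 to the newly freed C4 hydroxyl, or the opening may be too slow to compete with base-induced decomposition of the epoxy enoate. The fallback sets out from 15 and returns at 17, without passing through 16. LiBr, AcOH, THF, rt should open the epoxide with bromide at C5 to give the trans bromohydrin F9. Tigloyl chloride, pyridine and DMAP should give the bromo tiglate F10. AgOAc in dry AcOH then replaces bromide by acetate with net retention at C5 through participation of the neighbouring C4 tigloyl ester (double inversion, acetate entering at C5, the carbon remote from the C3 ester), which gives 17.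

**Further compounds**
F1 | step 4 | tert-butyl 2-iodo-3-nitropropanoate (racemic) | CC(C)(C)OC(=O)C(I)C[N+](=O)[O-]
F2 | step 4 | tert-butyl (E)-3-nitroacrylate | CC(C)(C)OC(=O)/C=C/[N+](=O)[O-]
F3 | step 4 | racemic tert-butyl 3-[(6-methylheptanoyl)oxy]-2-nitrocyclohex-4-ene-1-carboxylate, nitro cis to the C3 ester and trans to the tert-butyl ester (enantiomer drawn: 1S,2R,3S) | CC(C)CCCCC(=O)O[C@H]1C=CC[C@H](C(=O)OC(C)(C)C)[C@H]1[N+](=O)[O-]
F4 | step 4 | racemic tert-butyl 4,5-epoxy-3-[(6-methylheptanoyl)oxy]-2-nitrocyclohexane-1-carboxylate, epoxide trans to the C3 ester (enantiomer drawn: 1S,2R,3R,4R,5R) | CC(C)CCCCC(=O)O[C@@H]1[C@H]([N+](=O)[O-])[C@@H](C(=O)OC(C)(C)C)C[C@H]2O[C@@H]12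
F5 | step 4 | tert-butyl (3S,4S,5S)-4,5-epoxy-3-[(6-methylheptanoyl)oxy]cyclohex-1-ene-1-carboxylate (enantiomer of 15) | CC(C)CCCCC(=O)O[C@H]1C=C(C(=O)OC(C)(C)C)C[C@@H]2O[C@H]12
F6 | step 5 | (1R,2S,6S)-2-(tert-butoxycarbonyl)-6-[(6-methylheptanoyl)oxy]cyclohex-4-ene-1-carboxylic acid (the C2 carboxylic acid corresponding to aldehyde 12) | CC(C)CCCCC(=O)O[C@H]1C=CC[C@H](C(=O)OC(C)(C)C)[C@H]1C(=O)O
F7 | step 5 | tert-butyl 2-chloro-3-[(6-methylheptanoyl)oxy]cyclohex-4-ene-1-carboxylate, C1 and C3 as in 12, both C2 epimers | CC(C)CCCCC(=O)O[C@H]1C=CC[C@H](C(=O)OC(C)(C)C)C1Cl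
F8 | step 5 | tert-butyl 2-chloro-4,5-epoxy-3-[(6-methylheptanoyl)oxy]cyclohexane-1-carboxylate, C1, C3, C4 and C5 as in 14, both C2 epimers | CC(C)CCCCC(=O)O[C@@H]1C(Cl)[C@@H](C(=O)OC(C)(C)C)C[C@H]2O[C@@H]12
F9 | step 7 | tert-butyl (3R,4S,5S)-5-bromo-4-hydroxy-3-[(6-methylheptanoyl)oxy]cyclohex-1-ene-1-carboxylate | CC(C)CCCCC(=O)O[C@@H]1C=C(C(=O)OC(C)(C)C)C[C@H](Br)[C@H]1O
F10 | step 7 | tert-butyl (3R,4S,5S)-5-bromo-3-[(6-methylheptanoyl)oxy]-4-{[(2E)-2-methylbut-2-enoyl]oxy}cyclohex-1-ene-1-carboxylate | CC(C)CCCCC(=O)O[C@@H]1C=C(C(=O)OC(C)(C)C)C[C@H](Br)[C@H]1OC(=O)/C(C)=C/C
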